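**Plan**

- Retrosynthesis first removes the MOM group on O2 of ring C, then cuts the allyl group of ring A at its vinyl–CH2 bond (back to a formyl group) and the A–O–B1 ether (SNAr of a B1 phenol on 4-fluoro-3-methoxybenzaldehyde).
- Ring B is cut at B4–B5 and B1–B6. It carries O on B1, O–ring C on B2 and OMe on B3 in a row, H on B4 and B6 and allyl on B5. This is the pattern left by the carbonyl carbon, C2 and C3 of a squarate-derived cyclobut-2-enone whose C4 holds H and a 1-allylvinyl group. The pieces are a 4-chlorocyclobutenone and a penta-1,4-dien-2-ylstannane.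
- The crowded B2–O–C1 ether is cut while B2 is still a vinylogous acid chloride carbon of the squarate. The ring C phenol comes from 5-bromo-2-hydroxy-3-methoxybenzaldehyde, in which O1 is masked as the formyl group.
- Forward order: ring C phenol (steps 1–3), mixed squarate with reduction and chlorination (steps 4–7), stannane (steps 8–9), ring B by coupling and ring expansion (step 10), ring A by SNAr and formyl-to-allyl conversion (steps 11–14), deprotection (step 15).
- The target has no stereocentre. The cyclobutenone intermediates are racemic at C4, and this centre is erased when ring B aromatises.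

Key step: step 10

Remark: 5-bromo-2-hydroxy-3-methoxybenzaldehyde, squaric acid, 2,3-dibromopropene and 4-fluoro-3-methoxybenzaldehyde are taken as purchasable; "allyl" means prop-2-en-1-yl throughout.

**Route**

Step 1
Reactants: 1 5-bromo-2-hydroxy-3-methoxybenzaldehyde
Product: 2 5-bromo-3-methoxy-2-(methoxymethoxy)benzaldehyde
Conditions: MOMCl, i-Pr2NEt, CH2Cl2, 0 °C to rt
Reagents that add atoms: chloromethyl methyl ether (MOMCl), COCCl
Why: O-alkylation of the only phenol (Williamson-type acetal formation) protects the future O2 of ring C while O1 is still a formyl group, so the two catechol oxygens never have to be told apart.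

Step 2
Reactants: 2 5-bromo-3-methoxy-2-(methoxymethoxy)benzaldehyde
Product: 4 5-bromo-3-methoxy-2-(methoxymethoxy)phenol, via formate ester 3 (not isolated)
Conditions: mCPBA, CH2Cl2, 0 °C to rt; then K2CO3 (cat.), MeOH, rt
Reagents that add atoms: 3-chloroperbenzoic acid (mCPBA), OOC(=O)c1cccc(Cl)c1
Why: Baeyer–Villiger oxidation, in which the electron-rich ortho-alkoxyaryl group migrates in preference to hydrogen and methanolysis of the aryl formate frees O1; the peracid is used before any alkene is present.

Step 3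
Reactants: 4 5-bromo-3-methoxy-2-(methoxymethoxy)phenol
Product: 5 5-allyl-3-methoxy-2-(methoxymethoxy)phenol
Conditions: allylSnBu3, Pd(PPh3)4 (5 mol %), toluene, 100 °C
Reagents that add atoms: allyltributylstannane, C=CC[Sn](CCCC)(CCCC)CCCC
Why: Stille (Migita–Kosugi) coupling, in which zerovalent palladium inserts into the aryl C–Br bond and the allyl group is transferred from tin under neutral conditions that should leave the free phenol and the MOM ether untouched.

Step 4
Reactants: 6 squaric acid (3,4-dihydroxycyclobut-3-ene-1,2-dione)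
Product: 7 3,4-dichlorocyclobut-3-ene-1,2-dione
Conditions: (COCl)2 (2.2 equiv), DMF (cat.), CH2Cl2, rt to 40 °C
Reagents that add atoms: oxalyl chloride, O=C(Cl)C(Cl)=O
Why: Acid chloride formation through the Vilsmeier-type chloroiminium ion, applied to the two vinylogous carboxylic acid groups of squaric acid.

Step 5
Reactants: 7 3,4-dichlorocyclobut-3-ene-1,2-dione, 5 5-allyl-3-methoxy-2-(methoxymethoxy)phenol
Product: 9 3-[5-allyl-3-methoxy-2-(methoxymethoxy)phenoxy]-4-methoxycyclobut-3-ene-1,2-dione, via ester chloride 8 (not isolated)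
Conditions: MeOH (1.0 equiv), CH2Cl2, 0 °C to rt, volatiles removed; then 5, i-Pr2NEt, CH2Cl2, −40 to 0 °C
Reagents that add atoms: methanol, CO
Why: Two vinylogous acyl substitutions (addition–elimination): the first chloride reacts with methanol without base and deactivates the second, which the phenoxide of 5 then displaces because chloride leaves far more readily than methoxide, so the hindered aryl ether is made on a reactive squarate carbon.

Step 6
Reactants: 9 3-[5-allyl-3-methoxy-2-(methoxymethoxy)phenoxy]-4-methoxycyclobut-3-ene-1,2-dione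
Product: 10 racemic 2-[5-allyl-3-methoxy-2-(methoxymethoxy)phenoxy]-4-hydroxy-3-methoxycyclobut-2-en-1-one
Conditions: LiAlH(OtBu)3 (1.05 equiv), THF, −78 °C; then pH 7 buffer
Reagents that add atoms: none
Why: 1,2-Hydride reduction of a squarate ester, expected at the carbonyl next to C–OMe because it is conjugated with the weaker aryloxy donor and is therefore the more electrophilic, which leaves the better stabilised vinylogous methyl ester; the new stereocentre is formed as a racemate.

Step 7
Reactants: 10 racemic 2-[5-allyl-3-methoxy-2-(methoxymethoxy)phenoxy]-4-hydroxy-3-methoxycyclobut-2-en-1-one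
Product: 11 racemic 2-[5-allyl-3-methoxy-2-(methoxymethoxy)phenoxy]-4-chloro-3-methoxycyclobut-2-en-1-one
Conditions: SOCl2, 2,6-lutidine, CH2Cl2, −20 to 0 °C
Reagents that add atoms: thionyl chloride, O=S(Cl)Cl
Why: Deoxychlorination through the chlorosulfite with a hindered base that traps HCl and spares the MOM ether; the 4-chloro isomer keeps the vinylogous ester conjugation and should be the favoured allylic chloride.

Step 8
Reactants: 12 2,3-dibromopropene
Product: 13 2-bromopenta-1,4-diene
Conditions: CH2=CHMgBr, CuI (5 mol %), THF, −20 to 0 °C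
Reagents that add atoms: vinylmagnesium bromide, C=C[Mg]Br
Why: Copper-catalysed allylic substitution of the allylic bromide, in which direct and allylically transposed attack give the same product and the vinylic bromide stays inert.

Step 9
Reactants: 13 2-bromopenta-1,4-diene
Product: 15 tributyl(penta-1,4-dien-2-yl)stannane, via 2-lithiopenta-1,4-diene 14 (not isolated)
Conditions: t-BuLi (2.0 equiv), Et2O, −78 °C; then Bu3SnCl, −78 °C to rt
Reagents that add atoms: tributyltin chloride, CCCC[Sn](Cl)(CCCC)CCCC
Why: Bromine–lithium exchange of a 2-bromoalkene followed by stannylation, kept at −78 °C so that the vinyllithium is trapped before it can remove a doubly allylic proton.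

Step 10
Reactants: 11 racemic 2-[5-allyl-3-methoxy-2-(methoxymethoxy)phenoxy]-4-chloro-3-methoxycyclobut-2-en-1-one, 15 tributyl(penta-1,4-dien-2-yl)stannane
Product: 19 5-allyl-2-[5-allyl-3-methoxy-2-(methoxymethoxy)phenoxy]-3-methoxyphenol, via dienylcyclobutenone 16 (not isolated), via dienylketene 17 (not isolated), via cyclohexadienone 18 (not isolated)
Conditions: Pd2(dba)3 (2.5 mol %), tri(2-furyl)phosphine (10 mol %), dioxane, 50 °C, then 100 °C
Reagents that add atoms: none
Why: Zerovalent palladium ionises the allylic C4–Cl bond of 11 to an η3-oxocyclobutenyl complex, the dienyl group is transferred from tin and reductive elimination at C4 gives 16; the closest known reaction type is this same Stille coupling and thermal benzannulation of 2,3-dialkyl and 2,3-dialkoxy 4-chlorocyclobutenones with alkenylstannanes, here applied to a 2-aryloxy case. On heating, 16 opens by reversible conrotatory 4π-electron ring opening, and the ketene isomer 17 with the dienyl group cis to the ketene is drained by disrotatory 6π-electron closure between the ketene carbon and the terminal methylene. Ring B thus closes as a six-membered carbocycle by electrocyclisation (bond B1–B6, after B4–B5 from the coupling), and dienone 18 enolises to phenol 19. No stereocentre is created and the one at C4 of 11 is erased. The step needs coupling at C4 and not at C2, which should follow because C2 is the more substituted, aryloxy-bearing terminus and coupling at C4 keeps the vinylogous ester conjugation. It also needs closure through the right alkene, which is secured because only the 1,1-disubstituted alkene bound to C4 is conjugated with the vinylketene while the allyl alkene is insulated by a CH2 group; the substituents on C1, C2 and C3 pass unchanged to B1, B2 and B3.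

Step 11
Reactants: 19 5-allyl-2-[5-allyl-3-methoxy-2-(methoxymethoxy)phenoxy]-3-methoxyphenol, 20 4-fluoro-3-methoxybenzaldehyde
Product: 21 4-{5-allyl-2-[5-allyl-3-methoxy-2-(methoxymethoxy)phenoxy]-3-methoxyphenoxy}-3-methoxybenzaldehyde
Conditions: K2CO3, DMF, 100 °C
Reagents that add atoms: none
Why: Nucleophilic aromatic substitution in which the para-formyl group stabilises the Meisenheimer adduct of the phenoxide of 19 and fluoride leaves; carbonate base should be too weak to move the allyl double bonds into conjugation.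

Step 12
Reactants: 21 4-{5-allyl-2-[5-allyl-3-methoxy-2-(methoxymethoxy)phenoxy]-3-methoxyphenoxy}-3-methoxybenzaldehyde
Product: 22 (4-{5-allyl-2-[5-allyl-3-methoxy-2-(methoxymethoxy)phenoxy]-3-methoxyphenoxy}-3-methoxyphenyl)methanol
Conditions: NaBH4, MeOH/THF, 0 °C
Reagents that add atoms: none
Why: Borohydride reduction of an aryl aldehyde, to which the alkenes, ethers and the MOM acetal are inert.

Step 13
Reactants: 22 (4-{5-allyl-2-[5-allyl-3-methoxy-2-(methoxymethoxy)phenoxy]-3-methoxyphenoxy}-3-methoxyphenyl)methanol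
Product: 23 5-allyl-1-[4-(bromomethyl)-2-methoxyphenoxy]-2-[5-allyl-3-methoxy-2-(methoxymethoxy)phenoxy]-3-methoxybenzene
Conditions: CBr4, PPh3, CH2Cl2, 0 °C
Reagents that add atoms: carbon tetrabromide, BrC(Br)(Br)Br
Why: Appel bromination of a primary benzylic alcohol under neutral conditions that should spare the MOM group and the alkenes.

Step 14
Reactants: 23 5-allyl-1-[4-(bromomethyl)-2-methoxyphenoxy]-2-[5-allyl-3-methoxy-2-(methoxymethoxy)phenoxy]-3-methoxybenzene
Product: 24 5-allyl-1-(4-allyl-2-methoxyphenoxy)-2-[5-allyl-3-methoxy-2-(methoxymethoxy)phenoxy]-3-methoxybenzene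
Conditions: CH2=CHSnBu3, Pd(PPh3)4 (5 mol %), toluene, 90 °C
Reagents that add atoms: tributyl(vinyl)stannane, C=C[Sn](CCCC)(CCCC)CCCC
Why: Stille coupling at a benzylic bromide, where oxidative addition of zerovalent palladium is fast, no β-hydrogen is present and vinyl transfer from tin completes the third allyl group without base.

Step 15
Reactants: 24 5-allyl-1-(4-allyl-2-methoxyphenoxy)-2-[5-allyl-3-methoxy-2-(methoxymethoxy)phenoxy]-3-methoxybenzene
Product: 25 4-allyl-2-[4-allyl-2-(4-allyl-2-methoxyphenoxy)-6-methoxyphenoxy]-6-methoxyphenol (target)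
Conditions: HCl (3 M aq.), MeOH, 50 °C
Reagents that add atoms: none
Why: Acid-catalysed acetal exchange removes the MOM group, while aryl ethers, methyl ethers and allyl groups are stable to dilute HCl.

**Compound list**

1 | 5-bromo-2-hydroxy-3-methoxybenzaldehyde | O=Cc1cc(Br)cc(OC)c1O | starting material
2 | 5-bromo-3-methoxy-2-(methoxymethoxy)benzaldehyde | O=Cc1cc(Br)cc(OC)c1OCOC | intermediate
3 | 5-bromo-3-methoxy-2-(methoxymethoxy)phenyl formate | O=COc1cc(Br)cc(OC)c1OCOC | intermediate
4 | 5-bromo-3-methoxy-2-(methoxymethoxy)phenol | Oc1cc(Br)cc(OC)c1OCOC | intermediate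
5 | 5-allyl-3-methoxy-2-(methoxymethoxy)phenol | Oc1cc(CC=C)cc(OC)c1OCOC | intermediate
6 | squaric acid (3,4-dihydroxycyclobut-3-ene-1,2-dione) | OC1=C(O)C(=O)C1=O | starting material
7 | 3,4-dichlorocyclobut-3-ene-1,2-dione | ClC1=C(Cl)C(=O)C1=O | intermediate
8 | 3-chloro-4-methoxycyclobut-3-ene-1,2-dione | COC1=C(Cl)C(=O)C1=O | intermediate
9 | 3-[5-allyl-3-methoxy-2-(methoxymethoxy)phenoxy]-4-methoxycyclobut-3-ene-1,2-dione | COC1=C(Oc2cc(CC=C)cc(OC)c2OCOC)C(=O)C1=O | intermediate
10 | racemic 2-[5-allyl-3-methoxy-2-(methoxymethoxy)phenoxy]-4-hydroxy-3-methoxycyclobut-2-en-1-one | O=C1C(Oc2cc(CC=C)cc(OC)c2OCOC)=C(OC)C1O | intermediate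
11 | racemic 2-[5-allyl-3-methoxy-2-(methoxymethoxy)phenoxy]-4-chloro-3-methoxycyclobut-2-en-1-one | O=C1C(Oc2cc(CC=C)cc(OC)c2OCOC)=C(OC)C1Cl | intermediate
12 | 2,3-dibromopropene | C=C(Br)CBr | starting material
13 | 2-bromopenta-1,4-diene | C=CCC(Br)=C | intermediate
14 | 2-lithiopenta-1,4-diene | [Li]C(=C)CC=C | intermediate
15 | tributyl(penta-1,4-dien-2-yl)stannane | C=CCC(=C)[Sn](CCCC)(CCCC)CCCC | intermediate
16 | racemic 2-[5-allyl-3-methoxy-2-(methoxymethoxy)phenoxy]-3-methoxy-4-(penta-1,4-dien-2-yl)cyclobut-2-en-1-one | O=C1C(Oc2cc(CC=C)cc(OC)c2OCOC)=C(OC)C1C(=C)CC=C | intermediate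
17 | (3E)-2-[5-allyl-3-methoxy-2-(methoxymethoxy)phenoxy]-3-methoxy-5-methylideneocta-1,3,7-trien-1-one (ketene, dienyl group cis to the ketene) | O=C=C(Oc1cc(CC=C)cc(OC)c1OCOC)/C(OC)=C\C(=C)CC=C | intermediate
18 | 5-allyl-2-[5-allyl-3-methoxy-2-(methoxymethoxy)phenoxy]-3-methoxycyclohexa-2,4-dien-1-one | O=C1CC(CC=C)=CC(OC)=C1Oc1cc(CC=C)cc(OC)c1OCOC | intermediate
19 | 5-allyl-2-[5-allyl-3-methoxy-2-(methoxymethoxy)phenoxy]-3-methoxyphenol | Oc1cc(CC=C)cc(OC)c1Oc1cc(CC=C)cc(OC)c1OCOC | intermediate
20 | 4-fluoro-3-methoxybenzaldehyde | O=Cc1ccc(F)c(OC)c1 | starting material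
21 | 4-{5-allyl-2-[5-allyl-3-methoxy-2-(methoxymethoxy)phenoxy]-3-methoxyphenoxy}-3-methoxybenzaldehyde | O=Cc1ccc(Oc2cc(CC=C)cc(OC)c2Oc2cc(CC=C)cc(OC)c2OCOC)c(OC)c1 | intermediate
22 | (4-{5-allyl-2-[5-allyl-3-methoxy-2-(methoxymethoxy)phenoxy]-3-methoxyphenoxy}-3-methoxyphenyl)methanol | OCc1ccc(Oc2cc(CC=C)cc(OC)c2Oc2cc(CC=C)cc(OC)c2OCOC)c(OC)c1 | intermediate
23 | 5-allyl-1-[4-(bromomethyl)-2-methoxyphenoxy]-2-[5-allyl-3-methoxy-2-(methoxymethoxy)phenoxy]-3-methoxybenzene | BrCc1ccc(Oc2cc(CC=C)cc(OC)c2Oc2cc(CC=C)cc(OC)c2OCOC)c(OC)c1 | intermediate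
24 | 5-allyl-1-(4-allyl-2-methoxyphenoxy)-2-[5-allyl-3-methoxy-2-(methoxymethoxy)phenoxy]-3-methoxybenzene | C=CCc1ccc(Oc2cc(CC=C)cc(OC)c2Oc2cc(CC=C)cc(OC)c2OCOC)c(OC)c1 | intermediate
25 | 4-allyl-2-[4-allyl-2-(4-allyl-2-methoxyphenoxy)-6-methoxyphenoxy]-6-methoxyphenol | C=CCc1ccc(Oc2cc(CC=C)cc(OC)c2Oc2cc(CC=C)cc(OC)c2O)c(OC)c1 | target

**Step count**

Total: 15 steps. Longest linear sequence: 12 steps (1, 2, 3, 5, 6, 7, 10, 11, 12, 13, 14, 15).

**Steps most likely to fail**

Step 10. Transfer of the α-branched dienyl group from tin may be slow, so that the cyclobutenyl–palladium intermediate loses aryloxide or couples at C2 and gives the regioisomeric phenol. The skipped diene may also isomerise at palladium. The fallback makes the B4–B5 bond by carbonyl addition instead of cross-coupling and removes the extra oxygen later. It sets out from squarate 9. 2-Lithiopenta-1,4-diene 14 is added at −78 °C to the carbonyl that the hydride attacks in step 6, giving racemic 2-[5-allyl-3-methoxy-2-(methoxymethoxy)phenoxy]-4-hydroxy-3-methoxy-4-(penta-1,4-dien-2-yl)cyclobut-2-en-1-one F1. Heating F1 in toluene at 110 °C under argon (Moore rearrangement, the hydroxyl turning outward so that the dienyl group lies cis to the ketene) should give 2-allyl-5-[5-allyl-3-methoxy-2-(methoxymethoxy)phenoxy]-6-methoxybenzene-1,4-diol F2. The less hindered hydroxyl of F2, flanked by H and corresponding to B1, is arylated with 20 (K2CO3, DMF) to 4-{5-allyl-2-[5-allyl-3-methoxy-2-(methoxymethoxy)phenoxy]-4-hydroxy-3-methoxyphenoxy}-3-methoxybenzaldehyde F3. The remaining hydroxyl on B4 is converted with Tf2O and pyridine into 2-allyl-5-[5-allyl-3-methoxy-2-(methoxymethoxy)phenoxy]-4-(4-formyl-2-methoxyphenoxy)-6-methoxyphenyl trifluoromethanesulfonate F4. Formate reduction of the aryl triflate (Pd(OAc)2, dppf, HCO2H, Et3N, DMF, 70 °C) comes back to the route at aldehyde 21.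

Step 6. Hydride delivery may not distinguish the two vinylogous ester carbonyls well enough, or may occur in conjugate fashion with loss of the aryloxide. The fallback removes the site question by reducing a symmetric squarate and bringing in the methoxy group afterwards. It sets out from dichloride 7, which with two equivalents of 5 and i-Pr2NEt gives 3,4-bis[5-allyl-3-methoxy-2-(methoxymethoxy)phenoxy]cyclobut-3-ene-1,2-dione F5. Reduction with LiAlH(OtBu)3 at −78 °C gives racemic 2,3-bis[5-allyl-3-methoxy-2-(methoxymethoxy)phenoxy]-4-hydroxycyclobut-2-en-1-one F6. Methanol with catalytic Et3N at 0 °C then adds to C3, the β-carbon of the enone, and expels only that aryloxide (vinylogous transesterification). This returns to the route at 10, and the released phenol 5 is recovered.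

Step 7. The C4 position may ionise during chlorination or work-up, with migration of chloride to C2, hydrolytic loss of the aryloxy group, or acid cleavage of the MOM group. The fallback avoids the chloride and uses a less ionisable allylic ester as the electrophile. It sets out from 10, which with Ac2O, pyridine and DMAP (cat.) in CH2Cl2 at 0 °C gives racemic 2-[5-allyl-3-methoxy-2-(methoxymethoxy)phenoxy]-3-methoxy-4-oxocyclobut-2-en-1-yl acetate F7. Coupling of F7 with stannane 15 under the conditions for allylic acetates (Pd2(dba)3, LiCl, DMF, 50 °C, then 100 °C) should pass through 16, 17 and 18 and comes back to the route at phenol 19.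

**Further compounds**

F1 | step 10 | racemic 2-[5-allyl-3-methoxy-2-(methoxymethoxy)phenoxy]-4-hydroxy-3-methoxy-4-(penta-1,4-dien-2-yl)cyclobut-2-en-1-one | O=C1C(Oc2cc(CC=C)cc(OC)c2OCOC)=C(OC)C1(O)C(=C)CC=C
F2 | step 10 | 2-allyl-5-[5-allyl-3-methoxy-2-(methoxymethoxy)phenoxy]-6-methoxybenzene-1,4-diol | Oc1cc(CC=C)c(O)c(OC)c1Oc1cc(CC=C)cc(OC)c1OCOC
F3 | step 10 | 4-{5-allyl-2-[5-allyl-3-methoxy-2-(methoxymethoxy)phenoxy]-4-hydroxy-3-methoxyphenoxy}-3-methoxybenzaldehyde | O=Cc1ccc(Oc2cc(CC=C)c(O)c(OC)c2Oc2cc(CC=C)cc(OC)c2OCOC)c(OC)c1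
F4 | step 10 | 2-allyl-5-[5-allyl-3-methoxy-2-(methoxymethoxy)phenoxy]-4-(4-formyl-2-methoxyphenoxy)-6-methoxyphenyl trifluoromethanesulfonate | O=Cc1ccc(Oc2cc(CC=C)c(OS(=O)(=O)C(F)(F)F)c(OC)c2Oc2cc(CC=C)cc(OC)c2OCOC)c(OC)c1
F5 | step 6 | 3,4-bis[5-allyl-3-methoxy-2-(methoxymethoxy)phenoxy]cyclobut-3-ene-1,2-dione | O=C1C(=O)C(Oc2cc(CC=C)cc(OC)c2OCOC)=C1Oc1cc(CC=C)cc(OC)c1OCOC
F6 | step 6 | racemic 2,3-bis[5-allyl-3-methoxy-2-(methoxymethoxy)phenoxy]-4-hydroxycyclobut-2-en-1-one | O=C1C(Oc2cc(CC=C)cc(OC)c2OCOC)=C(Oc2cc(CC=C)cc(OC)c2OCOC)C1O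
F7 | step 7 | racemic 2-[5-allyl-3-methoxy-2-(methoxymethoxy)phenoxy]-3-methoxy-4-oxocyclobut-2-en-1-yl acetate | CC(=O)OC1C(OC)=C(Oc2cc(CC=C)cc(OC)c2OCOC)C1=O
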